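The tetrahydrofuran (O1, C2 bearing pentyl, C3 bearing OH, C4 methylene, C5 bearing the side chain) is disconnected at C3–C4 and O1–C5. O1–C2–C3 comes from (S)-2-(triethylsilyloxy)heptanal; C4–C5 is the vinyl group of an α-chiral allylsilane whose silicon-bearing carbon becomes the acyloxy carbon C1'. A SnCl4-mediated formal [3+2] annulation forms both bonds at once, sets C3 and C5, and exploits the vicinal O1/C3–OH pair of the ring next to the exocyclic C1' oxygen, which is carried as a C–Si bond. Oxidation of C–Si with retention and a Mitsunobu esterification with inversion then install the palmitate.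

Key step: step 8

Remark: the antipodes of the two chiral catalysts (steps 1 and 7) are those expected to give the configurations stated and would be confirmed on a model substrate; ring atoms are numbered O1, C2 (pentyl), C3 (OH), C4, C5, and the side-chain carbinol carbon is C1'.

Step 1
Reactants: 1 (±)-2-pentyloxirane
Product: 2 (S)-heptane-1,2-diol
Conditions: (R,R)-Co(salen)(OAc) (trivalent cobalt, 0.5 mol %; salen = N,N'-bis(3,5-di-tert-butylsalicylidene)-1,2-cyclohexanediamine), H2O (0.45 equiv), THF, 0 °C → rt; diol separated from the unreacted epoxide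
Reagents that add atoms: water, O
Why: Hydrolytic kinetic resolution, in which the chiral cobalt–salen catalyst opens only the (S)-epoxide at its terminal carbon, so the existing stereocentre is untouched and the diol should be highly enantioenriched with sub-stoichiometric water.

Step 2
Reactants: 2 (S)-heptane-1,2-diol
Product: 3 (S)-1,2-bis(triethylsilyloxy)heptane
Conditions: Et3SiCl (2.3 equiv), imidazole, DMF, 0 °C → rt
Reagents that add atoms: chlorotriethylsilane, CC[Si](Cl)(CC)CC
Why: Standard imidazole-promoted silylation of both hydroxyl groups, with no stereocentre involved.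

Step 3
Reactants: 3 (S)-1,2-bis(triethylsilyloxy)heptane
Product: 5 (S)-2-(triethylsilyloxy)heptanal, via alkoxysulfonium chloride 4 (not isolated)
Conditions: (COCl)2, DMSO, CH2Cl2, −78 → −40 °C; then Et3N, −78 → 0 °C; used crude
Reagents that add atoms: none
Why: Under Swern conditions a primary triethylsilyl ether is cleaved and oxidised directly while the secondary one survives, so the α-silyloxy aldehyde should form in one operation, kept cold to avoid epimerisation.

Step 4
Reactants: 6 prop-2-yn-1-ol; 7 9-bromonon-1-ene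
Product: 9 dodec-11-en-2-yn-1-ol, via dilithiated propargyl alcohol 8 (not isolated)
Conditions: LiNH2 (2.2 equiv), NH3 (l)/THF, −33 °C; then 7, −33 °C → rt
Reagents that add atoms: none
Why: Alkylation of the propargyl alcohol dianion, which should occur at the more nucleophilic acetylide carbon and leave the terminal alkene untouched.

Step 5
Reactants: 9 dodec-11-en-2-yn-1-ol
Product: 10 (E)-dodeca-2,11-dien-1-ol
Conditions: LiAlH4, THF, 0 °C → reflux; aqueous potassium sodium tartrate
Reagents that add atoms: none
Why: Alkoxide-directed trans-hydroalumination of the propargylic alcohol followed by protonolysis should give the (E)-allylic alcohol only, the isolated alkene being inert to hydride.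

Step 6
Reactants: 10 (E)-dodeca-2,11-dien-1-ol
Product: 11 diethyl (E)-dodeca-2,11-dien-1-yl phosphate
Conditions: (EtO)2P(O)Cl, pyridine, DMAP (cat.), CH2Cl2, 0 °C
Reagents that add atoms: diethyl chlorophosphate, CCOP(=O)(Cl)OCC
Why: Routine O-phosphorylation of a primary allylic alcohol to give the leaving group for allylic substitution.

Step 7
Reactants: 11 diethyl (E)-dodeca-2,11-dien-1-yl phosphate
Product: 12 (S)-3-[dimethyl(phenyl)silyl]dodeca-1,11-diene
Conditions: PhMe2Si–Bpin, CuCl (5 mol %), chiral NHC·HCl ligand precursor (6 mol %, antipode giving the (S)-silane), NaOMe, CH2Cl2, 0 °C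
Reagents that add atoms: (dimethylphenylsilyl)boronic acid pinacol ester, C[Si](C)(c1ccccc1)B1OC(C)(C)C(C)(C)O1
Why: Copper-catalysed enantioselective γ-selective (SN2') allylic silylation, in which the silyl–copper species made by methoxide activation of the Si–B bond adds to one enantiotopic alkene face under control of the chiral carbene ligand and so sets the silicon-bearing stereocentre.

Step 8
Reactants: 5 (S)-2-(triethylsilyloxy)heptanal; 12 (S)-3-[dimethyl(phenyl)silyl]dodeca-1,11-diene
Product: 14 (2S,3S,5R)-5-[(1S)-1-[dimethyl(phenyl)silyl]dec-9-en-1-yl]-2-pentyltetrahydrofuran-3-ol, via beta-silyl cation 13 (not isolated)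
Conditions: SnCl4 (1.1 equiv), CH2Cl2, −78 °C (5 precomplexed, then 12); aqueous NaHCO3
Reagents that add atoms: none
Why: SnCl4 chelates the aldehyde and silyl ether oxygens of 5, the terminal CH2 of 12 adds to the aldehyde carbon anti to the C–Si bond (SE2' geometry) to form C3–C4 and a β-silyl (siliranium-type) cation at C5, and the silyl ether oxygen O1 captures this cation anti to silicon with loss of Et3SiCl. The closest known reaction type is the Lewis acid-mediated formal [3+2] annulation of α-silyloxy aldehydes with allylsilanes, a Hosomi–Sakurai addition followed by ether-oxygen capture of the cation and a relative of the Prins cyclisation. The ring O1–C2–C3–C4–C5 closes by 5-exo opening of the siliranium ion at C5. C3 is set by Cram-chelate control from C2 (attack on the aldehyde face opposite the pentyl group, giving the 2,3-cis relationship), and C5 is set by the silicon-bearing stereocentre of 12 through the anti/anti course in the conformer with the allylic hydrogen eclipsing the vinyl group, which gives the (5R,1'S) erythro arrangement and the 2,5-trans ring. The step needs O1 capture to beat loss of silicon (simple allylation) and closure by the tin alkoxide after a 1,2-silyl shift; the hindered secondary PhMe2Si group, the five-membered closure and the easy loss of Et3Si from oxygen favour it, and the isolated terminal alkene is far less nucleophilic than the allylsilane.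

Step 9
Reactants: 14 (2S,3S,5R)-5-[(1S)-1-[dimethyl(phenyl)silyl]dec-9-en-1-yl]-2-pentyltetrahydrofuran-3-ol
Product: 15 [(1S)-1-[(2R,4S,5S)-4-[(4-methoxybenzyl)oxy]-5-pentyltetrahydrofuran-2-yl]dec-9-en-1-yl](dimethyl)phenylsilane
Conditions: NaH, 4-methoxybenzyl chloride, Bu4NI (cat.), DMF, 0 °C → rt
Reagents that add atoms: 4-methoxybenzyl chloride, COc1ccc(CCl)cc1
Why: Williamson etherification of the ring alcohol, which protects C3–OH so that only the C1' oxygen made in the next step is later esterified.

Step 10
Reactants: 15 [(1S)-1-[(2R,4S,5S)-4-[(4-methoxybenzyl)oxy]-5-pentyltetrahydrofuran-2-yl]dec-9-en-1-yl](dimethyl)phenylsilane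
Product: 16 (1S)-1-[(2R,4S,5S)-4-[(4-methoxybenzyl)oxy]-5-pentyltetrahydrofuran-2-yl]dec-9-en-1-ol
Conditions: KH, t-BuOOH, DMF, 0 °C → rt; then Bu4NF, 60 °C
Reagents that add atoms: tert-butyl hydroperoxide, CC(C)(C)OO
Why: Tamao–Fleming oxidation in its basic peroxide variant, in which the phenyl group leaves silicon first and the alkyl group then migrates from silicon to oxygen with retention at C1', under acid-free and electrophile-free conditions that the terminal alkene and the benzyl ether should tolerate.

Step 11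
Reactants: 16 (1S)-1-[(2R,4S,5S)-4-[(4-methoxybenzyl)oxy]-5-pentyltetrahydrofuran-2-yl]dec-9-en-1-ol; 17 hexadecanoic acid
Product: 19 (1R)-1-[(2R,4S,5S)-4-[(4-methoxybenzyl)oxy]-5-pentyltetrahydrofuran-2-yl]dec-9-en-1-yl hexadecanoate, via alkoxyphosphonium palmitate 18 (not isolated)
Conditions: PPh3, DIAD, toluene, 0 °C → rt
Reagents that add atoms: none
Why: Mitsunobu esterification, in which the carboxylate displaces the alkoxyphosphonium group by SN2 with inversion, converting the erythro (1'S) alcohol into the threo (1'R) palmitate in the same step that attaches the acyl chain.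

Step 12
Reactants: 19 (1R)-1-[(2R,4S,5S)-4-[(4-methoxybenzyl)oxy]-5-pentyltetrahydrofuran-2-yl]dec-9-en-1-yl hexadecanoate
Product: 20 (1R)-1-[(2R,4S,5S)-4-hydroxy-5-pentyltetrahydrofuran-2-yl]dec-9-en-1-yl hexadecanoate
Conditions: DDQ, CH2Cl2/pH 7 buffer, 0 °C → rt
Reagents that add atoms: none
Why: Oxidative cleavage of the 4-methoxybenzyl ether by DDQ (benzylic oxidation to the oxocarbenium ion and hydrolysis), which should leave the ester, the terminal alkene and all stereocentres untouched.

Compound list
1 | (±)-2-pentyloxirane | CCCCCC1CO1 | starting material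
2 | (S)-heptane-1,2-diol | CCCCC[C@H](O)CO | intermediate
3 | (S)-1,2-bis(triethylsilyloxy)heptane | CCCCC[C@H](O[Si](CC)(CC)CC)CO[Si](CC)(CC)CC | intermediate
4 | dimethyl{[(2S)-2-(triethylsilyloxy)heptyl]oxy}sulfonium chloride (not isolated) | CCCCC[C@H](O[Si](CC)(CC)CC)CO[S+](C)C.[Cl-] | intermediate
5 | (S)-2-(triethylsilyloxy)heptanal | CCCCC[C@H](O[Si](CC)(CC)CC)C=O | intermediate
6 | prop-2-yn-1-ol | OCC#C | starting material
7 | 9-bromonon-1-ene | BrCCCCCCCC=C | starting material
8 | dilithiated propargyl alcohol (lithium 3-lithioprop-2-yn-1-olate, not isolated) | [Li]OCC#C[Li] | intermediate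
9 | dodec-11-en-2-yn-1-ol | OCC#CCCCCCCCC=C | intermediate
10 | (E)-dodeca-2,11-dien-1-ol | OC/C=C/CCCCCCCC=C | intermediate
11 | diethyl (E)-dodeca-2,11-dien-1-yl phosphate | CCOP(=O)(OCC)OC/C=C/CCCCCCCC=C | intermediate
12 | (S)-3-[dimethyl(phenyl)silyl]dodeca-1,11-diene | C=C[C@@H]([Si](C)(C)c1ccccc1)CCCCCCCC=C | intermediate
13 | β-silyl cation at C5 as its trichlorotin alkoxide with chloride counter-ion (not isolated) | CCCCC[C@H](O[Si](CC)(CC)CC)[C@@H](O[Sn](Cl)(Cl)Cl)C[CH+][C@@H]([Si](C)(C)c1ccccc1)CCCCCCCC=C.[Cl-] | intermediate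
14 | (2S,3S,5R)-5-[(1S)-1-[dimethyl(phenyl)silyl]dec-9-en-1-yl]-2-pentyltetrahydrofuran-3-ol | C=CCCCCCCC[C@H]([Si](C)(C)c1ccccc1)[C@H]2C[C@H](O)[C@H](CCCCC)O2 | intermediate
15 | [(1S)-1-[(2R,4S,5S)-4-[(4-methoxybenzyl)oxy]-5-pentyltetrahydrofuran-2-yl]dec-9-en-1-yl](dimethyl)phenylsilane | C=CCCCCCCC[C@H]([Si](C)(C)c1ccccc1)[C@H]2C[C@H](OCc3ccc(OC)cc3)[C@H](CCCCC)O2 | intermediate
16 | (1S)-1-[(2R,4S,5S)-4-[(4-methoxybenzyl)oxy]-5-pentyltetrahydrofuran-2-yl]dec-9-en-1-ol | C=CCCCCCCC[C@H](O)[C@H]1C[C@H](OCc2ccc(OC)cc2)[C@H](CCCCC)O1 | intermediate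
17 | hexadecanoic (palmitic) acid | CCCCCCCCCCCCCCCC(=O)O | starting material
18 | alkoxytriphenylphosphonium palmitate of 16 (not isolated) | C=CCCCCCCC[C@H](O[P+](c1ccccc1)(c1ccccc1)c1ccccc1)[C@H]2C[C@H](OCc3ccc(OC)cc3)[C@H](CCCCC)O2.CCCCCCCCCCCCCCCC(=O)[O-] | intermediate
19 | (1R)-1-[(2R,4S,5S)-4-[(4-methoxybenzyl)oxy]-5-pentyltetrahydrofuran-2-yl]dec-9-en-1-yl hexadecanoate | C=CCCCCCCC[C@@H](OC(=O)CCCCCCCCCCCCCCC)[C@H]1C[C@H](OCc2ccc(OC)cc2)[C@H](CCCCC)O1 | intermediate
20 | (1R)-1-[(2R,4S,5S)-4-hydroxy-5-pentyltetrahydrofuran-2-yl]dec-9-en-1-yl hexadecanoate (CNP0115574.1) | C=CCCCCCCC[C@@H](OC(=O)CCCCCCCCCCCCCCC)[C@H]1C[C@H](O)[C@H](CCCCC)O1 | target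

Total step count: 12. Longest linear sequence: 9 steps (steps 4 to 12).

Steps most likely to fail

Step 8. The weakly basic silyl ether may chelate SnCl4 incompletely, so that the allylsilane adds with Felkin–Anh facial selectivity and the C3 epimer forms; loss of silicon from the β-silyl cation before O1 closes is the second danger. The fallback sets out from 5 and 12 and accepts Felkin–Anh control: the annulation is run with monodentate BF3·OEt2 in CH2Cl2 at −78 °C and should give the 2,3-trans alcohol (2S,3R,5R)-5-[(1S)-1-[dimethyl(phenyl)silyl]dec-9-en-1-yl]-2-pentyltetrahydrofuran-3-ol F1. Oxidation with Dess–Martin periodinane should give (2S,5R)-5-[(1S)-1-[dimethyl(phenyl)silyl]dec-9-en-1-yl]-2-pentyldihydrofuran-3(2H)-one F2. Reduction with LiBH(s-Bu)3 at −78 °C, hydride arriving anti to the neighbouring pentyl group, should give the 2,3-cis alcohol, and the route is rejoined at 14.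

Step 10. Fluoride or alkoxide may trigger β-elimination of the β-silyl ether (opening of the ring) faster than oxidation at the hindered silicon. The fallback sets out from 15 and makes this elimination the intended reaction: BF3·OEt2 in CH2Cl2 at −20 °C should open the ring by anti-elimination to the (E)-alkenol (6S,7S,9E)-7-[(4-methoxybenzyl)oxy]nonadeca-9,18-dien-6-ol F3. Shi epoxidation of the internal alkene (the antipode of the fructose-type chiral ketone that gives the (9S,10S)-epoxide, KHSO5, buffered MeCN/dimethoxymethane, 0 °C; the terminal alkene reacts much more slowly) should give (6S,7S,9S,10S)-9,10-epoxy-7-[(4-methoxybenzyl)oxy]nonadec-18-en-6-ol F4. Camphorsulfonic acid in CH2Cl2 should then close the ring by 5-exo opening of the epoxide with inversion at C9, and the route is rejoined at 16.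

Step 11. Displacement at the hindered α-alkoxy carbinol by the weakly acidic fatty acid may be slow, so that elimination or esterification with retention through an acyloxyphosphonium pathway competes. The fallback sets out from 16: Dess–Martin oxidation should give the ketone 1-[(2R,4S,5S)-4-[(4-methoxybenzyl)oxy]-5-pentyltetrahydrofuran-2-yl]dec-9-en-1-one F5. Reduction with LiBH(s-Bu)3 at −78 °C under Felkin–Anh control should give the threo alcohol (1R)-1-[(2R,4S,5S)-4-[(4-methoxybenzyl)oxy]-5-pentyltetrahydrofuran-2-yl]dec-9-en-1-ol F6. Acylation with palmitoyl chloride, pyridine and DMAP in CH2Cl2 rejoins the route at 19.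

Further compounds
F1 | step 8 | (2S,3R,5R)-5-[(1S)-1-[dimethyl(phenyl)silyl]dec-9-en-1-yl]-2-pentyltetrahydrofuran-3-ol | C=CCCCCCCC[C@H]([Si](C)(C)c1ccccc1)[C@H]2C[C@@H](O)[C@H](CCCCC)O2
F2 | step 8 | (2S,5R)-5-[(1S)-1-[dimethyl(phenyl)silyl]dec-9-en-1-yl]-2-pentyldihydrofuran-3(2H)-one | C=CCCCCCCC[C@H]([Si](C)(C)c1ccccc1)[C@H]2CC(=O)[C@H](CCCCC)O2
F3 | step 10 | (6S,7S,9E)-7-[(4-methoxybenzyl)oxy]nonadeca-9,18-dien-6-ol | CCCCC[C@H](O)[C@@H](OCc1ccc(OC)cc1)C/C=C/CCCCCCCC=C
F4 | step 10 | (6S,7S,9S,10S)-9,10-epoxy-7-[(4-methoxybenzyl)oxy]nonadec-18-en-6-ol | CCCCC[C@H](O)[C@@H](OCc1ccc(OC)cc1)C[C@@H]2O[C@H]2CCCCCCCC=C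
F5 | step 11 | 1-[(2R,4S,5S)-4-[(4-methoxybenzyl)oxy]-5-pentyltetrahydrofuran-2-yl]dec-9-en-1-one | C=CCCCCCCCC(=O)[C@H]1C[C@H](OCc2ccc(OC)cc2)[C@H](CCCCC)O1
F6 | step 11 | (1R)-1-[(2R,4S,5S)-4-[(4-methoxybenzyl)oxy]-5-pentyltetrahydrofuran-2-yl]dec-9-en-1-ol | C=CCCCCCCC[C@@H](O)[C@H]1C[C@H](OCc2ccc(OC)cc2)[C@H](CCCCC)O1
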